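# Proposed total synthesis of CNP0261875.1 (compound 18) from (R)-limonene through a cis-fused bicyclic β-lactone

## Analysis of the target

Target 18 consists of two carbocycles joined by one methylene bridge. Ring B (C1–C6) is a fully substituted, dearomatised acylphloroglucinol, an enolised triketone with an isobutyryl group at C2. Ring A (C1'–C5') is a trisubstituted cyclopentane.

Ring A carries three contiguous stereocentres. C1' (S) is the CH that holds the bridge, C2' (R) is the tertiary carbinol with a methyl group, and C5' (R) is the CH that holds the isopropenyl group. The hydroxyl and the bridge are cis, and the bridge and the isopropenyl group are trans.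

Ring B holds one isolated all-carbon quaternary stereocentre, C6 (methyl and prenyl; R in the drawn tautomer). It lies four bonds from C1' across a freely rotating CH2, so ring A cannot relay stereochemical information to it.

The tertiary alcohol ionises easily in acid. It would then lose a proton or be captured by a neighbouring enol oxygen of ring B as a pyran. The prenyl and isopropenyl alkenes are sensitive to acid and oxidants. The triketone is acidic, chelating, easily oxidised and easily over-alkylated.

The synthesis is hard on three counts:
- building the cis hydroxyl/bridge array without retro-aldol cleavage or dehydration;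
- attaching the hindered C1' substituent to ring B;
- fixing C6 without help from the substrate.

The strategy rests on the array O–C2'–C1'–CH2(bridge). Raised to the acid oxidation level at the bridge carbon, it is a β-hydroxy acid whose oxygen and carboxyl carbon are cis on adjacent ring-A atoms. It can therefore be closed to a 2-oxetanone fused across C1'–C2', a 6-oxabicyclo[3.2.0]heptan-7-one, which can only be cis-fused. What remains, C5' with its isopropenyl group and a ten-carbon count, maps directly onto C4 of limonene.

## Retrosynthetic reasoning

**C6–prenyl bond.** The last bond made is the one between C6 and the prenyl CH2. This takes 18 back to the flat, hexasubstituted aromatic compound 15 and the prenyl donor 17, itself made from 16.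
- Cutting here keeps the fragile dearomatised triketone out of every earlier step.
- In 15 no ring CH is left, so C-alkylation can only dearomatise. The choice is reduced to the methyl-bearing carbon or the much more crowded carbon that bears the bridge.
- The forward reaction must prefer C over O, the methyl-bearing carbon over the bridge-bearing one, the linear over the branched prenyl terminus, and one face of the ring.
- Ring A is too far away to help with the face. An uncatalysed alkylation would erode any catalyst control, so an allylic carbonate that reacts only through a chiral palladium catalyst is preferred to an allylic halide.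

**Aryl–CH2 bond.** Next the bond between ring-B carbon C4 and the bridge carbon is cut, giving aldehyde 10 and the acylated arene 13.
- The other bridge bond (CH2–C1') is left alone. Forming it would require substitution at a secondary ring carbon flanked by two stereocentres.
- The chosen cut uses the innate nucleophilicity of the single free ring CH of 13.
- In the forward sense, condensation gives the o-quinone methide 14, and a hydride donor reduces it in the same flask. The bridge carbon thus falls from the aldehyde to the CH2 level without a separate deoxygenation.

**Acyl group of the arene.** Compound 13 is cut at the aryl–acyl bond into 11 and 12. The two free ring positions of 11 are equivalent by symmetry, so the acylation poses no regiochemical question, and the first acyl group deactivates the ring towards a second.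

**Redox adjustment.** Aldehyde 10 is traced through diol 9 to β-lactone 8. No skeletal bond is cut. The lactone carbonyl carbon is the future bridge carbon and the lactone ring oxygen is the future hydroxyl. Full reduction followed by selective reoxidation of the only oxidisable alcohol is more dependable than a partial reduction of a strained lactone.

**Key disconnection.** In 8 the C1–C5 ring bond (future C1'–C2') and the acyl C–O bond are cut together, giving the acyclic keto acid 5.
- Two rings, two skeletal bonds and two stereocentres are gained in one operation from a compound with a single stereocentre.
- A plain aldol at this position would be reversible and prone to dehydration, and the hydroxyl/carbonyl relation would be open. Capture of the aldolate as the four-membered lactone removes all three problems.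
- The forward reaction must turn the acid, and not the methyl ketone, into the nucleophile. It must also form the new ring CH trans to the isopropenyl group.

**Chiral pool.** Keto acid 5 is the product of oxidative opening of the ring alkene of 1, and is traced back through aldehyde 4, diol 3 and epoxide 2. All ten carbons of 1 are kept, and its stereocentre becomes C5' with the required configuration. The only demand is that the trisubstituted alkene be distinguished from the isopropenyl group.

## Alternatives that were turned down

**Alternative 1:** The bridge-to-C1' bond and the C2'–O bond are cut together.
- *Disconnection.* This leads to the o-quinone methide A4, made by oxidising the enolic C-methyl group of the dearomatised core A3, and to the methylcyclopentene A2. A2 would come from 1 by ring contraction, with the isopropenyl group masked as a silyloxypropyl chain.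
- *Forward key step.* A hetero-Diels–Alder reaction joins the CH2 terminus of A4 to the alkene CH, and a ring-B carbonyl oxygen to the methyl-bearing alkene carbon. The product is the cis-fused cyclopenta-pyran A1.
- *In favour.* Suprafacial addition guarantees the cis oxygen/bridge relation. The polarity of the partners matches, and approach anti to the side chain gives the trans relation to C5'. The plan is convergent and avoids the labile aldehyde 10. C6 is set on a small achiral precursor, where enantiopurity can be checked and upgraded before the fragments meet. On these last two points it is stronger than the chosen route.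
- *Against.*
  - A1 is not the target, because its tertiary oxygen is locked in a vinylogous ester. Opening it must break the sp2 C–O bond of an electron-rich system that is anionic under base, while acid breaks the tertiary alkyl C–O bond and leads to elimination.
  - The isopropenyl alkene is more accessible than the trisubstituted ring alkene. It therefore has to be masked (adding a throw-away stereocentre) and rebuilt by desilylation, activation and elimination.
  - The prenyl group of A4 is a competing internal dienophile.
  - A2 requires one carbon of 1 to be excised.
- *Comparison.* The chosen strategy releases the free tertiary alcohol and an untouched isopropenyl group straight from its key intermediate. It uses all ten carbons of 1 and needs far fewer steps before and after the key step.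

**Alternative 2:** Ring A is cut between C5' and C4', leading to the cross-conjugated divinyl ketone A6.
- *Forward key step.* Acid activation triggers a 4π conrotatory closure between the silyl-bearing vinyl terminus and the isopropenyl-bearing carbon. Loss of silicon fixes the position of the enone alkene, and protonation sets the α-carbon, giving the trans cyclopentenone A5.
- *In favour.* The method is catalytic and independent of the chiral pool. A later methyl addition to the ketone, anti to the neighbouring silyloxymethyl group, would place the hydroxyl cis to the bridge carbon as required. On that point it equals the chosen plan.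
- *Against.*
  - In A6 the isopropenyl group extends the pentadienyl cation, which opens competing cyclisation, proton-loss and oligomerisation channels.
  - A dienyl substituent is a poor handle for torquoselection.
  - The α-stereocentre of A5 is both enolisable and β to a silyloxy group. Epimerisation and β-elimination therefore threaten during the conjugate reduction (which must also spare the isopropenyl group) and during the basic methyl addition.
  - After several steps to A6, three more are needed merely to reach diol 9.
- *Comparison.* Independence from the chiral pool brings little here, since both enantiomers of limonene are sold. The chosen route reaches 9 in five steps, with one stereocentre bought and two fixed by the ring fusion and the resident centre.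

**Alternative 3:** Ring A is cut between C1' and C5', leading to the β-hydroxy ester A8 with a tethered (E)-allylic chloride. A8 would be made from (R)-linalool A9 by converting the vinyl group into an acetate arm and by allylic oxidation and chlorination of the far alkene.
- *Forward key step.* Double deprotonation gives a chelated alkoxide–enolate. Its α-carbon attacks the CH= terminus in a 5-exo SN2′ displacement, closing the cyclopentane and unveiling the isopropenyl group in ester A7.
- *In favour.* The tertiary carbinol stereocentre is bought rather than made. A7 is sturdier than a β-lactone and is one reduction away from 9. Ring closure and isopropenyl formation coincide. On the first two points it is stronger than the chosen plan.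
- *Against.*
  - Two stereocentres must be set in one open transition state. The ester/hydroxyl relation depends on the chelate surviving, and the C5' configuration depends on a modest chair-versus-boat preference.
  - A hard enolate has no intrinsic bias for SN2′ attack.
  - The lithium alkoxide of a tertiary β-hydroxy ester can fragment by retro-aldol.
  - Reaching A8 needs two chemoselective alkene functionalisations, about twice the number of steps needed for 5.
- *Comparison.* The chosen strategy has only one open selectivity question in its key step, because the ring fusion dictates the hydroxyl/acyl relation, and its precursor takes three steps.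

Key step: step 4

Assumption: 18 is treated as the enol tautomer drawn for the target (the descriptor 6R refers to it), and the ligand in step 10 is defined as whichever enantiomer directs the prenyl group to the required face, since the sense of induction cannot be derived with confidence for this nucleophile.

## Route

Step 1
Reactants: 1 (R)-(+)-limonene
Product: 2 (4R)-limonene 1,2-oxide (cis/trans mixture at C1/C2)
Conditions: mCPBA (1.0 equiv), CH2Cl2, 0 °C
Reagents that add atoms: mCPBA, O=C(OO)c1cccc(Cl)c1
Why: Prilezhaev epoxidation; the trisubstituted ring alkene is more electron-rich than the 1,1-disubstituted isopropenyl alkene, so one equivalent of peracid at low temperature should react there. Both epoxide diastereomers are carried on because C1 and C2 lose their stereochemistry in step 2, and C4 is untouched.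

Step 2
Reactants: 2 (4R)-limonene 1,2-oxide
Product: 4 (3R)-6-oxo-3-(prop-1-en-2-yl)heptanal, via limonene-1,2-diol 3 (not isolated)
Conditions: H5IO6, THF/H2O, 0 °C → rt
Reagents that add atoms: water, O
Why: The acidic reagent hydrolyses the epoxide to diol 3, which undergoes Malaprade glycol cleavage in the same flask. The isopropenyl group has no vicinal oxygen function and should survive the short exposure to dilute acid, and the stereocentre is not involved.

Step 3
Reactants: 4 (3R)-6-oxo-3-(prop-1-en-2-yl)heptanal
Product: 5 (3R)-6-oxo-3-(prop-1-en-2-yl)heptanoic acid
Conditions: NaClO2, NaH2PO4, 2-methyl-2-butene (excess), t-BuOH/H2O, rt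
Reagents that add atoms: sodium chlorite, [Na+].[O-]Cl=O
Why: Pinnick oxidation converts the aldehyde selectively, leaving the methyl ketone untouched. The excess of the more nucleophilic scavenger alkene takes up hypochlorous acid before it can reach the isopropenyl group.

Step 4
Reactants: 5 (3R)-6-oxo-3-(prop-1-en-2-yl)heptanoic acid
Product: 8 (1S,2R,5R)-5-methyl-2-(prop-1-en-2-yl)-6-oxabicyclo[3.2.0]heptan-7-one, via tosyl mixed anhydride 6 (not isolated), via acylpyridinium tosylate 7 (not isolated)
Conditions: TsCl, 4-pyrrolidinopyridine (cat.), i-Pr2NEt, LiCl, CH2Cl2, rt, slow addition of 5 at high dilution
Reagents that add atoms: none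
Why: This is a nucleophile-catalysed aldol-lactonisation of a keto acid, a known route to carbocycle-fused β-lactones. TsCl turns 5 into mixed anhydride 6, the pyridine catalyst displaces tosylate to give 7, and i-Pr2NEt removes the strongly acidified α-proton of 7 to give its ammonium enolate, whereas the methyl ketone is not enolised by an amine base and remains the electrophile, assisted by Li+. The enolate carbon adds to the ketone carbon in a 5-(enolexo)-exo-trig closure that forms the cyclopentane, and the new tertiary alkoxide attacks the acylpyridinium carbon in a 4-exo-trig closure that forms the β-lactone and releases the catalyst. C1 is controlled by the resident C2 stereocentre: to avoid A(1,3) strain its C–H bond lies in the enolate plane, the tether and the isopropenyl group occupy opposite faces, the isopropenyl group sits pseudo-equatorial on the forming ring, and the acyl carbon therefore ends trans to it. C5 is controlled by ring strain, since only the aldolate with oxygen cis to the acyl group can close a four-membered ring on a cyclopentane, while the other aldolate can only revert. Of four conceivable diastereomers two are thus excluded by the ring fusion, and only the choice between anti and syn to the isopropenyl group is left to the substrate. Slow addition at high dilution should suppress intermolecular acylation, and lactonisation withdraws the aldolate from retro-aldol and dehydration equilibria.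

Step 5
Reactants: 8 (1S,2R,5R)-5-methyl-2-(prop-1-en-2-yl)-6-oxabicyclo[3.2.0]heptan-7-one
Product: 9 (1R,2R,3R)-2-(hydroxymethyl)-1-methyl-3-(prop-1-en-2-yl)cyclopentan-1-ol
Conditions: LiAlH4, Et2O, 0 °C; aq. NaOH work-up
Reagents that add atoms: none
Why: Hydride reduction of a strained lactone proceeds by acyl–oxygen cleavage, so the C–O bond at the tertiary centre and all three stereocentres are retained. Hydride attack on the activated carbonyl should be faster than enolisation, and the isolated alkene is inert.

Step 6
Reactants: 9 (1R,2R,3R)-2-(hydroxymethyl)-1-methyl-3-(prop-1-en-2-yl)cyclopentan-1-ol
Product: 10 (1S,2R,5R)-2-hydroxy-2-methyl-5-(prop-1-en-2-yl)cyclopentane-1-carbaldehyde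
Conditions: TEMPO (cat.), PhI(OAc)2, dry CH2Cl2, 0 °C → rt; used at once without chromatography
Reagents that add atoms: none
Why: Oxoammonium oxidation converts the primary alcohol, the tertiary alcohol cannot be oxidised, and no strong base is present that could start retro-aldol cleavage or β-elimination. The formyl group is already on the less crowded side (trans to both isopropenyl and methyl), so α-epimerisation has no driving force.

Step 7
Reactants: 11 2-methylphloroglucinol; 12 isobutyryl chloride
Product: 13 1-(2,4,6-trihydroxy-3-methylphenyl)-2-methylpropan-1-one
Conditions: AlCl3, CH2Cl2/PhNO2, 0 → 40 °C; aq. HCl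
Reagents that add atoms: none
Why: Friedel–Crafts acylation; the two free ring positions of 11 are equivalent by symmetry, so only one C-acyl product is possible. The chelated acyl group deactivates the ring towards a second acylation.

Step 8
Reactants: 10 (1S,2R,5R)-2-hydroxy-2-methyl-5-(prop-1-en-2-yl)cyclopentane-1-carbaldehyde; 13 1-(2,4,6-trihydroxy-3-methylphenyl)-2-methylpropan-1-one
Product: 15 1-(2,4,6-trihydroxy-3-{[(1S,2R,5R)-2-hydroxy-2-methyl-5-(prop-1-en-2-yl)cyclopentyl]methyl}-5-methylphenyl)-2-methylpropan-1-one, via o-quinone methide 14 (not isolated)
Conditions: L-proline (cat.), Hantzsch ester (diethyl 2,6-dimethyl-1,4-dihydropyridine-3,5-dicarboxylate), MeCN, rt, Ar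
Reagents that add atoms: none
Why: Three-component reductive alkylation (Knoevenagel-type condensation followed by transfer hydrogenation); the only free ring CH of 13, which behaves as a masked cyclic 1,3-dicarbonyl carbon, adds to the activated aldehyde and dehydration gives 14, which accepts hydride at its exocyclic carbon and rearomatises. The dihydropyridine reduces neither the free aldehyde nor the chelated aryl ketone, the hydroxyl cannot add to 14 because that would form an oxetane, and no ring-A stereocentre is changed.

Step 9
Reactants: 16 3-methylbut-2-en-1-ol (prenol)
Product: 17 methyl 3-methylbut-2-en-1-yl carbonate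
Conditions: ClCO2Me, pyridine, CH2Cl2, 0 °C
Reagents that add atoms: methyl chloroformate, COC(=O)Cl
Why: Standard O-acylation of a primary allylic alcohol with a chloroformate. The carbonate is unreactive towards phenolates without a metal catalyst, which is what step 10 requires.

Step 10
Reactants: 15 1-(2,4,6-trihydroxy-3-{[(1S,2R,5R)-2-hydroxy-2-methyl-5-(prop-1-en-2-yl)cyclopentyl]methyl}-5-methylphenyl)-2-methylpropan-1-one; 17 methyl 3-methylbut-2-en-1-yl carbonate
Product: 18 (6R)-3,5-dihydroxy-4-{[(1S,2R,5R)-2-hydroxy-2-methyl-5-(prop-1-en-2-yl)cyclopentyl]methyl}-6-methyl-6-(3-methylbut-2-en-1-yl)-2-(2-methylpropanoyl)cyclohexa-2,4-dien-1-one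
Conditions: Pd2(dba)3·CHCl3 (cat.), chiral DACH-phenyl ligand [N,N'-trans-cyclohexane-1,2-diylbis(2-diphenylphosphinobenzamide)] (cat., the enantiomer that gives 6R), 17 (1.0 equiv), degassed CH2Cl2, 0 °C → rt, Ar
Reagents that add atoms: none
Why: Proposed new method: the closest known reaction types are the intermolecular Pd-catalysed asymmetric allylic dearomatisation of substituted naphthols, the Pd-catalysed dearomative prenylation of indoles with prenyl carbonates and the non-asymmetric Pd-allyl dearomatisation of acylphloroglucinols, whereas a face-selective prenylation of a hexasubstituted acylphloroglucinol has not been shown. Pd(0) ionises 17 with loss of CO2, the liberated methoxide deprotonates the most acidic OH of 15 (para to the acyl group), and the soft phenolate attacks the unsubstituted terminus of the η3-prenyl ligand from outside the metal to give the linear prenyl group, while any O-prenyl ether is re-ionised by Pd(0) and drains into the irreversible C–C product. Both carbons ortho to that oxygen are activated alike, so the much smaller methyl group should direct attack to its own carbon, and the new quaternary stereocentre C6 is set by the chiral ligand pocket (catalyst control), because ring A is too remote and the carbonate has no uncatalysed background reaction.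

## Compound list

1 | (R)-(+)-limonene | CC1=CC[C@@H](CC1)C(C)=C | starting material
2 | (4R)-limonene 1,2-oxide (cis/trans mixture at C1/C2) | CC12OC1C[C@@H](CC2)C(C)=C | intermediate
3 | (4R)-limonene-1,2-diol (not isolated) | CC1(O)C(O)C[C@@H](CC1)C(C)=C | intermediate
4 | (3R)-6-oxo-3-(prop-1-en-2-yl)heptanal | C=C(C)[C@@H](CC=O)CCC(C)=O | intermediate
5 | (3R)-6-oxo-3-(prop-1-en-2-yl)heptanoic acid | C=C(C)[C@@H](CC(=O)O)CCC(C)=O | intermediate
6 | mixed anhydride of 5 with 4-methylbenzenesulfonic acid (not isolated) | C=C(C)[C@@H](CC(=O)OS(=O)(=O)c1ccc(C)cc1)CCC(C)=O | intermediate
7 | 1-acyl-4-(pyrrolidin-1-yl)pyridinium tosylate of 5 (not isolated) | C=C(C)[C@@H](CC(=O)[n+]1ccc(cc1)N1CCCC1)CCC(C)=O.Cc1ccc(cc1)S(=O)(=O)[O-] | intermediate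
8 | (1S,2R,5R)-5-methyl-2-(prop-1-en-2-yl)-6-oxabicyclo[3.2.0]heptan-7-one | C=C(C)[C@@H]1CC[C@@](C)(O2)[C@H]1C2=O | intermediate
9 | (1R,2R,3R)-2-(hydroxymethyl)-1-methyl-3-(prop-1-en-2-yl)cyclopentan-1-ol | C=C(C)[C@@H]1CC[C@@](C)(O)[C@H]1CO | intermediate
10 | (1S,2R,5R)-2-hydroxy-2-methyl-5-(prop-1-en-2-yl)cyclopentane-1-carbaldehyde | C=C(C)[C@@H]1CC[C@@](C)(O)[C@H]1C=O | intermediate
11 | 2-methylphloroglucinol | Cc1c(O)cc(O)cc1O | starting material
12 | isobutyryl chloride | CC(C)C(=O)Cl | starting material
13 | 1-(2,4,6-trihydroxy-3-methylphenyl)-2-methylpropan-1-one | CC(C)C(=O)c1c(O)cc(O)c(C)c1O | intermediate
14 | o-quinone methide from 10 and 13 (not isolated; alkene geometry open) | C=C(C)[C@@H]1CC[C@@](C)(O)[C@H]1C=C1C(=O)C(C)=C(O)C(C(=O)C(C)C)=C1O | intermediate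
15 | 1-(2,4,6-trihydroxy-3-{[(1S,2R,5R)-2-hydroxy-2-methyl-5-(prop-1-en-2-yl)cyclopentyl]methyl}-5-methylphenyl)-2-methylpropan-1-one | C=C(C)[C@@H]1CC[C@@](C)(O)[C@H]1Cc1c(O)c(C)c(O)c(C(=O)C(C)C)c1O | intermediate
16 | 3-methylbut-2-en-1-ol (prenol) | CC(C)=CCO | starting material
17 | methyl 3-methylbut-2-en-1-yl carbonate | COC(=O)OCC=C(C)C | intermediate
18 | (6R)-3,5-dihydroxy-4-{[(1S,2R,5R)-2-hydroxy-2-methyl-5-(prop-1-en-2-yl)cyclopentyl]methyl}-6-methyl-6-(3-methylbut-2-en-1-yl)-2-(2-methylpropanoyl)cyclohexa-2,4-dien-1-one | C=C(C)[C@@H]1CC[C@@](C)(O)[C@H]1CC1=C(O)[C@@](C)(CC=C(C)C)C(=O)C(C(=O)C(C)C)=C1O | target

## Step count and risk assessment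

Total step count: 10.
Longest linear sequence: 8 (steps 1–6, 8 and 10). Steps 7 and 9 are single-step side branches.

**Step 10 (Proposed new method).**
- *What may go wrong.* The most likely failure is weak facial discrimination. The nucleophile is flat, and the two flanks of the reacting carbon differ only at remote positions. Competing attack at the bridge-bearing carbon and a second prenylation are also possible. The reaction may slow at high conversion, because the more acidic product takes up the base released in each turnover.
- *Fallback (known chemistry).* Stereocontrol is given up and replaced by separation. Starting from 15, a classical alkylative dearomatisation with prenyl bromide (CC(C)=CCBr) and aqueous KOH at 0 °C under argon should give 18 together with the 6S epimer F1. This reaction type is established for acylphloroglucinols. Ring A is enantiopure, so the two products are diastereomers and can be separated by chromatography. The route is rejoined at 18.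

**Step 4 (key step).**
- *What may go wrong.* Possible failures are incomplete anti selectivity relative to the isopropenyl group, sluggish addition to the poorly electrophilic methyl ketone so that intermolecular acylation takes over, and loss of the strained lactone by hydrolysis or decarboxylation during isolation. A chiral isothiourea catalyst in its matched sense would be the first variation.
- *Fallback.* The change of approach builds the ring by condensation and installs the oxygen afterwards.
  - Starting from 4, piperidinium acetate-catalysed aldol condensation should give (5S)-2-methyl-5-(prop-1-en-2-yl)cyclopent-1-ene-1-carbaldehyde F2.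
  - Weitz–Scheffer epoxidation (H2O2, NaOH, MeOH) touches only the electron-poor alkene and should occur anti to the isopropenyl group. It should give (1S,2S,5R)-5-methyl-2-(prop-1-en-2-yl)-6-oxabicyclo[3.1.0]hexane-1-carbaldehyde F3.
  - Reductive opening of the α-C–O bond (SmI2, THF/MeOH, low temperature), followed by protonation to the less crowded α-epimer, returns to the route at 10.

**Step 8.**
- *What may go wrong.* The secondary amine that activates the aldehyde can also start enamine-driven loss of the β-hydroxyl or iminium-driven retro-aldol opening of ring A. The doubly flanked formyl group is hindered, so these processes, or capture of the quinone methide by a second molecule of 13, may outrun the desired sequence.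
- *Fallback.* C–C bond formation is separated from reduction, and amines are avoided altogether. Starting from 10 and 13, condensation with 4-methylbenzenesulfinic acid in CH2Cl2 should give the benzylic p-tolyl sulfone F4, as a mixture at the sulfonyl-bearing carbon. NaBH4 in EtOH then eliminates sulfinate and reduces the quinone methide as it forms. The route is rejoined at 15.

**Step 6.**
- *What may go wrong.* During oxidation, work-up or storage the free β-hydroxy aldehyde may undergo retro-aldol ring opening, β-elimination or α-epimerisation.
- *Fallback.* The diol is avoided and the hydroxyl is masked before the aldehyde exists.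
  - Starting from 8, aminolysis with MeNH(OMe)·HCl/i-PrMgCl should give the β-hydroxy Weinreb amide F5.
  - TESOTf/2,6-lutidine should give its triethylsilyl ether F6.
  - DIBAL-H at −78 °C should give the silyl-protected aldehyde F7, which can no longer undergo retro-aldol cleavage.
  - Coupling with 13 under the conditions of step 8 should give the silyl-protected arene F8.
  - HF·pyridine removes the silyl group, and the route is rejoined at 15.

## Further compounds

F1 | step 10 | 6S epimer of 18 | C=C(C)[C@@H]1CC[C@@](C)(O)[C@H]1CC1=C(O)[C@](C)(CC=C(C)C)C(=O)C(C(=O)C(C)C)=C1O
F2 | step 4 | (5S)-2-methyl-5-(prop-1-en-2-yl)cyclopent-1-ene-1-carbaldehyde | C=C(C)[C@@H]1CCC(C)=C1C=O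
F3 | step 4 | (1S,2S,5R)-5-methyl-2-(prop-1-en-2-yl)-6-oxabicyclo[3.1.0]hexane-1-carbaldehyde | C=C(C)[C@@H]1CC[C@@]2(C)O[C@@]12C=O
F4 | step 8 | benzylic p-tolyl sulfone of 15 (mixture at the sulfonyl-bearing carbon) | C=C(C)[C@@H]1CC[C@@](C)(O)[C@H]1C(c1c(O)c(C)c(O)c(C(=O)C(C)C)c1O)S(=O)(=O)c1ccc(C)cc1
F5 | step 6 | β-hydroxy Weinreb amide from 8 | C=C(C)[C@@H]1CC[C@@](C)(O)[C@H]1C(=O)N(C)OC
F6 | step 6 | triethylsilyl ether of F5 | C=C(C)[C@@H]1CC[C@@](C)(O[Si](CC)(CC)CC)[C@H]1C(=O)N(C)OC
F7 | step 6 | triethylsilyl ether of 10 | C=C(C)[C@@H]1CC[C@@](C)(O[Si](CC)(CC)CC)[C@H]1C=O
F8 | step 6 | triethylsilyl ether of 15 (at the tertiary hydroxyl) | C=C(C)[C@@H]1CC[C@@](C)(O[Si](CC)(CC)CC)[C@H]1Cc1c(O)c(C)c(O)c(C(=O)C(C)C)c1O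
A1 | alternative 1 | cis-fused cyclopenta-pyran hetero-Diels–Alder adduct with TBS-oxypropyl side chain | CC(CO[Si](C)(C)C(C)(C)C)[C@@H]1CC[C@@](C)(O2)[C@H]1CC1=C2[C@@](C)(CC=C(C)C)C(=O)C(C(=O)C(C)C)=C1O
A2 | alternative 1 | TBS ether of 2-(3-methylcyclopent-2-en-1-yl)propan-1-ol (ring stereocentre derived from 1) | CC(CO[Si](C)(C)C(C)(C)C)[C@@H]1CCC(C)=C1
A3 | alternative 1 | dearomatised core with enolic C-methyl group | CC1=C(O)[C@@](C)(CC=C(C)C)C(=O)C(C(=O)C(C)C)=C1O
A4 | alternative 1 | o-quinone methide from A3 | C=C1C(=O)[C@@](C)(CC=C(C)C)C(=O)C(C(=O)C(C)C)=C1O
A5 | alternative 2 | trans-4-(prop-1-en-2-yl)-5-(triisopropylsilyloxymethyl)cyclopent-2-en-1-one | C=C(C)[C@@H]1C=CC(=O)[C@H]1CO[Si](C(C)C)(C(C)C)C(C)C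
A6 | alternative 2 | β-trimethylsilyl divinyl ketone (geometry of the trisubstituted alkene not stereodetermining) | C=C(C)C=C(CO[Si](C(C)C)(C(C)C)C(C)C)C(=O)/C=C/[Si](C)(C)C
A7 | alternative 3 | methyl 2-hydroxy-2-methyl-5-(prop-1-en-2-yl)cyclopentane-1-carboxylate (ester cis to OH, trans to isopropenyl) | C=C(C)[C@@H]1CC[C@@](C)(O)[C@H]1C(=O)OC
A8 | alternative 3 | methyl (E)-8-chloro-3-hydroxy-3,7-dimethyloct-6-enoate (carbinol configuration as in A9) | COC(=O)C[C@](C)(O)CC/C=C(\C)CCl
A9 | alternative 3 | (R)-linalool | C=C[C@](C)(O)CCC=C(C)C
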